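## Structural features

The target is a homoadamantane-type cage: a bicyclo[3.3.1]nonane-2,4,9-trione (ring B = C1–C2–C3–C4–C5–C9, ring A = C1–C8–C7–C6–C5–C9) whose C3 and C7 are tied by the two-carbon bridge C11–C10, with a gem-dimethylcyclopentane (C3, C11, C12, C13, C14) fused on the C3–C11 bond so that C3 is spiro to ring B. C1 carries a benzoyl group next to the gem-dimethyl carbon C8, C5 carries an (E)-geranyl chain, and the three ring-B carbonyls (C2, C4, C9, with oxygens O2, O4, O9) are flanked only by fully substituted carbons. There are five stereocentres, C1, C3, C5, C7 and C11 (1S,3S,5R,7R,11R in this numbering); the first four are cage atoms whose relative configuration the cage enforces, so C11 is the only independent centre. C11 also decides the constitution of the cage: the ring-B arm that is cis to C10 on the cyclopentane (C2–C1) must become the arm bonded to C8 and to the benzoyl group, and the other arm (C4–C5) the one bonded to C6 and to geranyl. The fragile groups are the non-enolisable β-polyketone, which nucleophiles can open by retro-Claisen cleavage, and the two trisubstituted alkenes of the geranyl chain, which do not tolerate strong acid, electrophiles or hydrogenation. The real difficulty is congestion (the contiguous C12–C11–C3 array, the C1–C8 bond between two fully substituted carbons, two substituted bridgeheads) together with the need to tell two constitutionally identical arms of ring B apart. The key step uses the fact that ring B at the trione oxidation level is a phloroglucinol and that C3 bears nothing but the cyclopentane: ipso attack of a flat, mirror-symmetric 4-alkyl-3,5-dimethoxyphenol on a tethered allyl unit forms C3–C11, closes the cyclopentane and leaves C11 as the single centre to control.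

## Logic of the disconnections

28 is cut at the C1–acyl bond into 25 and 26. An ordinary enolate next to C8 would acylate on oxygen, whereas a bridgehead carbanion inside the finished cage can only react at carbon, so the acyl group goes in last. The gain is the loss of the aryl ketone and of the quaternary C1; 25 has one acidic hydrogen only. The forward step needs a hindered amide base that removes C1–H without adding to three ketones, and substitution with retention.

25 is cut at C5–C6 (with C7–H) to 24. C5 is flanked by two carbonyls and is therefore a natural radical site, and C6 is the terminal carbon of an exocyclic alkene held directly over it. The cut removes ring A, the cage and two stereocentres (C5, C7) at once, with the geranyl group already on C5. The forward step must close 6-endo rather than 5-exo, and hydrogen transfer from tin must be slower than ring closure.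

24 is cut at C5–Br to 23, and 23 at the C5–geranyl bond to 21 and 22. In 21 the dione C4–C5–C9 is the only unhindered acidic site (C1 is a hindered bridgehead), so both electrophiles are directed to C5. The gain is the removal of the C10 side chain. The forward steps need C- over O-allylation, mono-allylation, retention of the E alkene, and bromination at the enol carbon in the presence of isolated alkenes.

21 is cut at C1–C8 and reconnected as O2–C6 to give 20. The exocyclic methylene at C7 next to a quaternary C8 bonded to a ketone α-carbon is the retron of a [3,3] shift of an allyl vinyl ether, the dependable way to bond an enol carbon to a fully substituted allyl terminus. The hardest C–C bond of the molecule becomes a C–O bond. The forward step must pass through a boat-like transition state bridged by C3–C11–C10.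

20 is cut at O2–C6 to 19, and 19 is traced to its bis(methyl enol ether) 18. Only O2, on the arm cis to C10, can close a seven-membered ether ring with C6, so this cut is where the two arms are told apart and where C3 stops being stereogenic in the retrosynthetic direction. The forward steps need hydrolysis of two vinylogous esters without acid (the allylic alcohol ionises easily) and O- rather than C-alkylation.

18 is traced through 17 to 13 and 14, and 13 to 11 and 12. The terminal vinyl carbon C7 must gain two carbon substituents, C6 and C8. Hydroformylation adds C6 and leaves C7 α to a carbonyl group, where it condenses with the three-carbon ketal 14; reduction then gives the allylic alcohol. The side chain is thereby reduced to a vinyl group. The forward steps need linear selectivity and must leave the dienone alone.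

11 is cut at C3–C11 to 10 (key step). The precursor is simplified to an achiral arene with an allylic carbonate, and one catalyst sets the only independent stereocentre. A free triphenol would be the simplest precursor, but it would need a global demethylation in the presence of an allylic alcohol and a carbonate formation that spares three phenols, it offers two ortho oxygens for O-alkylation, and it would give an acidic trione that has to be masked anyway. 10 therefore carries the two ortho oxygens as methyl ethers and only the para oxygen free. The forward step needs attack at the hindered inner allyl terminus by a carbon flanked by two methoxy groups.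

10 is cut at O–Si to 9, and 9 at the alkene to 7 and 8 (cross-metathesis). This shortens the chain to a vinyl group on the quaternary carbon and installs the carbonate while the phenol is masked. The forward step needs a metathesis at a vinyl group next to a quaternary centre.

7 is cut at the aryl–CH2 bond to 5 (as 6) and 3; 5 comes from 4, and 3 from 1 through 2. The arene is metalated between its two methoxy groups and the gem-dimethyl carbon is bought ready-made. The forward step needs lithiation away from the bulky silyl ether and clean SN2 alkylation.

## Other disconnections considered

Alternative 1: The cut is C4–C5, the last bond of ring B. In the forward direction keto aldehyde A2 would already hold ring A, the first seven-membered ring, the cyclopentane, the geranyl group on C5 and a silyl ether at C2. LiN(iPr)2 would deprotonate it at C5 (the other α-carbon of the C9 ketone, C1, is a hindered bridgehead), and the enolate would add to the neopentylic, non-enolisable aldehyde on C3 to give aldol A1, closing ring B and the second seven-membered ring together.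
- In its favour: the quaternary C5 is made with the geranyl group in place, so no bridgehead alkylation, halogen or tin is needed. The two arms of ring B are built one after the other, so the problem of telling them apart never arises. On both points it is better than the chosen plan.
- Against it here: A2 must already carry C1, C2, C3, C7 and C11 in the right relative and absolute sense, and the aldol creates none of them. The aldol is reversible, and retro-aldol opening of a strained cage is a real competitor. After A1 there remain a desilylation, two alcohol oxidations and the same bridgehead benzoylation that ends the chosen route.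
- Comparison: on structure it leaves the cage for the end but moves all stereochemical work to the front, where the chosen plan needs one catalyst-controlled centre. On mechanism it is a substrate-controlled two-electron closure against a catalytic enantioselective one. On step economy the route to A2 is likely to exceed the sixteen-step line of the chosen plan, while the steps after A1 are about equal in number to the chosen endgame.

Alternative 2: The cut is C5–C6, made through a temporary C5–C7 bond. In the forward direction Rh2(esp)2 would decompose the 2-diazo-1,3-dione A4 and the carbenoid at C5 would add across the exocyclic C7=C6 alkene to give cyclopropane A3; reductive cleavage of C5–C7 would then leave ring A.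
- In its favour: carbenoid addition to a 1,1-disubstituted alkene is fast and stereospecific. Both candidate bonds are formed, so no 5-exo versus 6-endo question arises, and no tin is used. On these points it is the equal or the better of the radical closure chosen here (step 16).
- Against it here: A4 presupposes a C1 that is already quaternary (benzoyl and C8), which is the hardest centre to make before the cage exists. C5 ends as C–H, so the geranyl group must enter by bridgehead alkylation. An acceptor/acceptor carbenoid next to ketone oxygens can divert to carbonyl ylides, dihydrofurans or C–H insertion at C10.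
- Comparison: on structure it is an endgame variant fully compatible with the chosen key step. On mechanism it trades a radical chain for carbenoid chemistry plus a dissolving-metal or SmI2 reduction. On step economy it needs four operations (diazo transfer, cyclopropanation, opening, bridgehead alkylation) where the chosen route uses three (allylation, bromination, radical closure). It is kept as the fallback for step 16.

Alternative 3: The cuts are C11–C12 and C3–C14, which make the gem-dimethylcyclopentane. In the forward direction, fac-Ir(ppy)3 and visible light would turn redox-active ester A7 into the 4-chloro-2-methylbutan-2-yl radical, which adds to the β-carbon of alkylidene malonate A6. Reduction to the malonate anion and displacement of chloride would then give cyclopentane A5.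
- In its favour: the most hindered bond of the cyclopentane (C11–C12, next to a quaternary carbon) is made by a tertiary radical, which tolerates congestion better than attack on an allyl–metal terminus; here it is better than the chosen key step. The materials are cheap, and the ring arrives in about three steps against seven for 11.
- Against it here: the photocatalyst does not control C11, the one centre that dictates the whole cage, so a chiral Lewis acid, an auxiliary or a resolution would have to be added. Ring B must then be built from the two ester carbons (C2, C4) of a neopentylic gem-diester and a three-carbon C1–C9–C5 unit, whereas the chosen plan obtains ring B from an arene. The benzyloxymethyl arm (C10) still needs the same homologation as the vinyl group of 11.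
- Comparison: on structure it builds the small ring first and the six-membered ring second, the reverse of the chosen order. On mechanism it is a radical–polar crossover without stereocontrol against a two-electron enantioselective allylation. On step economy the early saving is likely to be spent again on ring B, so the totals should be about equal.

Key step: step 7

Remarks before the steps:
- The R descriptor at C11 of 11 was checked atom by atom against the cage configuration of 28 (C10 cis to the C2 arm, C12 gauche to it) and is consistent; no structure needed correction.
- Assumption: the (Ra,R,R) antipode of the phosphoramidite is taken to expose the Re face of C11 to the arene, as this catalyst family usually does with linear E-allyl carbonates; if the opposite sense is found, the (Sa,S,S) ligand is used and nothing else changes.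
- Enolisable di- and triones are written in one tautomeric form (19 and 21 as triketones, 23 as the C4 enol); this is a drawing convention.

## Steps

Step 1
Reactants: 1 methyl 3,3-dimethylpent-4-enoate
Product: 2 3,3-dimethylpent-4-en-1-ol
Conditions: LiAlH4, Et2O, 0 °C
Reagents that add atoms: none
Why: Hydride reduction of the ester to the primary alcohol; the isolated vinyl group is inert to LiAlH4.

Step 2
Reactants: 2 3,3-dimethylpent-4-en-1-ol
Product: 3 5-iodo-3,3-dimethylpent-1-ene
Conditions: I2, PPh3, imidazole, CH2Cl2, 0 °C to rt
Reagents that add atoms: iodine, II
Why: Appel-type iodination; iodide displaces the oxyphosphonium group by SN2 at the primary carbon, so no cation and no skeletal shift is involved.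

Step 3
Reactants: 4 3,5-dimethoxyphenol
Product: 5 (3,5-dimethoxyphenoxy)tri(propan-2-yl)silane
Conditions: i-Pr3SiCl, imidazole, DMF, rt
Reagents that add atoms: chlorotri(propan-2-yl)silane, CC(C)[Si](Cl)(C(C)C)C(C)C
Why: Silylation of the phenol; the bulky silyl ether removes the acidic hydrogen, survives organolithium reagents and is a poor directing group.

Step 4
Reactants: 5 (3,5-dimethoxyphenoxy)tri(propan-2-yl)silane; 3 5-iodo-3,3-dimethylpent-1-ene
Product: 7 [4-(3,3-dimethylpent-4-en-1-yl)-3,5-dimethoxyphenoxy]tri(propan-2-yl)silane, via aryllithium 6 (not isolated)
Conditions: n-BuLi (0.98 equiv), THF, 0 °C to rt; then 3, 0 °C to rt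
Reagents that add atoms: none
Why: Directed ortho-lithiation at the carbon between the two methoxy groups (the positions next to the bulky, weakly coordinating silyloxy group are not metalated), then SN2 alkylation of the aryllithium by the unhindered primary iodide. A slight deficit of n-BuLi avoids iodine–lithium exchange on 3.

Step 5
Reactants: 7 [4-(3,3-dimethylpent-4-en-1-yl)-3,5-dimethoxyphenoxy]tri(propan-2-yl)silane; 8 methyl prop-2-en-1-yl carbonate (allyl methyl carbonate)
Product: 9 (2E)-6-{2,6-dimethoxy-4-[tri(propan-2-yl)silyloxy]phenyl}-4,4-dimethylhex-2-en-1-yl methyl carbonate
Conditions: RuCl2(=CHPh)(PCy3)(H2IMes) (second-generation Grubbs catalyst, 5 mol%), 8 (5 equiv), CH2Cl2, 40 °C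
Reagents that add atoms: none
Why: Olefin cross-metathesis; a vinyl group on a quaternary carbon does not homodimerise and should couple with the excess unhindered partner, and the bulk next to the new alkene should give the E isomer.

Step 6
Reactants: 9 (2E)-6-{2,6-dimethoxy-4-[tri(propan-2-yl)silyloxy]phenyl}-4,4-dimethylhex-2-en-1-yl methyl carbonate
Product: 10 (2E)-6-(4-hydroxy-2,6-dimethoxyphenyl)-4,4-dimethylhex-2-en-1-yl methyl carbonate
Conditions: Bu4NF, AcOH, THF, 0 °C
Reagents that add atoms: none
Why: Fluoride cleaves the aryl silyl ether; acetic acid keeps the phenol protonated so that it does not attack the carbonate.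

Step 7
Reactants: 10 (2E)-6-(4-hydroxy-2,6-dimethoxyphenyl)-4,4-dimethylhex-2-en-1-yl methyl carbonate
Product: 11 (1R)-1-ethenyl-6,10-dimethoxy-2,2-dimethylspiro[4.5]deca-6,9-dien-8-one
Conditions: [Ir(cod)Cl]2 (2.5 mol%), (Ra,R,R)-L (5 mol%; L = 1,1′-binaphthyl-2,2′-diyl N,N-bis(1-phenylethyl)phosphoramidite), n-PrNH2 (catalyst activation), Li2CO3, THF (0.02 M), 50 °C
Reagents that add atoms: none
Why: The amine-activated complex of monovalent iridium ionises the allylic carbonate, with loss of CO2 and methoxide, to an (η3-allyl) complex of trivalent iridium; methoxide, shuttled by Li2CO3, deprotonates the phenol, and the carbon para to the phenoxide oxygen, which is the ipso carbon C3, attacks the substituted allyl terminus C11 anti to the metal. The closest known reaction type is the iridium-catalysed intramolecular asymmetric allylic dearomatization of para-tethered phenols to spiro[4.5]cyclohexadienones. The cyclopentane closes in the 5-exo-trig mode onto the inner terminus; attack at the CH2 terminus would need a seven-membered ring and runs against the preference of iridium for the substituted carbon. C11 is the only new stereocentre and is set by the phosphoramidite, which fixes the allyl face open to the arene (the Re face of C11 for the R product); C3 is not stereogenic because its two arms are identical. The step needs C- over O-alkylation, and the substrate secures it: the free hydroxyl is para and cannot reach the allyl unit within the molecule, both ortho oxygens are methyl ethers, and only C3 lies five atoms from C11. The gem-dimethyl group at C12 favours the folded conformer, and dilution suppresses intermolecular O-allylation.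

Step 8
Reactants: 11 (1R)-1-ethenyl-6,10-dimethoxy-2,2-dimethylspiro[4.5]deca-6,9-dien-8-one; 12 carbon monoxide
Product: 13 3-[(1R)-6,10-dimethoxy-2,2-dimethyl-8-oxospiro[4.5]deca-6,9-dien-1-yl]propanal
Conditions: Rh(acac)(CO)2 (1 mol%), Xantphos (2 mol%), CO/H2 (1:1, 20 bar), PhMe, 80 °C
Reagents that add atoms: none
Why: Rhodium-catalysed hydroformylation; the vinyl group sits on a carbon flanked by two quaternary centres, so the acyl group can only be placed on the terminal carbon C7, and the trisubstituted β-methoxy enone double bonds do not insert. This adds C6 and leaves C7 α to a carbonyl group.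

Step 9
Reactants: 13 3-[(1R)-6,10-dimethoxy-2,2-dimethyl-8-oxospiro[4.5]deca-6,9-dien-1-yl]propanal; 14 2,2-dimethoxypropane
Product: 17 2-{[(1R)-6,10-dimethoxy-2,2-dimethyl-8-oxospiro[4.5]deca-6,9-dien-1-yl]methyl}-3-methylbut-2-enal, via silyl enol ether 15 (not isolated), via β-methoxy aldehyde 16 (not isolated)
Conditions: Me3SiOTf (1.6 equiv), i-Pr2NEt (1.3 equiv), CH2Cl2, 0 °C; then 14, −78 to 0 °C; then DBU, rt
Reagents that add atoms: none
Why: One-flask enol silane formation and Mukaiyama aldol addition to the ketal (the excess silyl triflate generates the oxocarbenium ion), then E1cB loss of methanol to the conjugated enal with the tetrasubstituted C7=C8 bond. The dienone has no enolisable hydrogen, and its push–pull alkenes are far weaker nucleophiles than the enol silane.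

Step 10
Reactants: 17 2-{[(1R)-6,10-dimethoxy-2,2-dimethyl-8-oxospiro[4.5]deca-6,9-dien-1-yl]methyl}-3-methylbut-2-enal
Product: 18 (1R)-1-[2-(hydroxymethyl)-3-methylbut-2-en-1-yl]-6,10-dimethoxy-2,2-dimethylspiro[4.5]deca-6,9-dien-8-one
Conditions: NaBH4 (0.5 equiv), CeCl3·7H2O, MeOH, −40 °C
Reagents that add atoms: none
Why: Luche 1,2-reduction of the enal; an aldehyde is reduced much faster than the doubly vinylogous carbonate carbonyl C9, and cerium suppresses conjugate reduction.

Step 11
Reactants: 18 (1R)-1-[2-(hydroxymethyl)-3-methylbut-2-en-1-yl]-6,10-dimethoxy-2,2-dimethylspiro[4.5]deca-6,9-dien-8-one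
Product: 19 (1R)-1-[2-(hydroxymethyl)-3-methylbut-2-en-1-yl]-2,2-dimethylspiro[4.5]decane-6,8,10-trione
Conditions: 2 M NaOH, dioxane/H2O, 80 °C; then 1 M HCl to pH 4, 0 °C
Reagents that add atoms: water, O
Why: Alkaline hydrolysis of both vinylogous esters by conjugate addition of hydroxide and loss of methoxide. Base is chosen because the tetrasubstituted allylic alcohol ionises in acid, and the trione survives as its delocalised anion until the cold acidification.

Step 12
Reactants: 19 (1R)-1-[2-(hydroxymethyl)-3-methylbut-2-en-1-yl]-2,2-dimethylspiro[4.5]decane-6,8,10-trione
Product: 20 tethered allyl enol ether (O2–C6 bond in a seven-membered ring O2–C2–C3–C11–C10–C7–C6; C1=C2 enol ether; ketones at C9 and C4; exocyclic C7=C8Me2; C2 arm cis to C10; C11 R)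
Conditions: PPh3, DIAD, THF (0.005 M, slow addition of 19), 0 °C to rt
Reagents that add atoms: none
Why: Intramolecular Mitsunobu O-alkylation of the vinylogous acid (pKa about 5) by the primary allylic alcohol with SN2 displacement at C6. Only O2, the oxygen on the arm cis to C10, can close a seven-membered ring, so this step tells the two arms apart and makes C3 stereogenic under the control of C11. O-alkylation is the usual course for cyclic 1,3-diones here, and dilution suppresses intermolecular etherification.

Step 13
Reactants: 20 tethered allyl enol ether
Product: 21 bridged trione (C1–C8 bond; exocyclic C7=C6H2; ketones at C2 C4 C9; C1–H anti to the C10 bridge; C3 and C11 as in 20)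
Conditions: PhMe, 150 °C, sealed tube
Reagents that add atoms: none
Why: Claisen rearrangement of the allyl vinyl ether C1=C2–O2–C6–C7=C8 through a boat-like transition state bridged by C3–C11–C10; it forms C1–C8 at the fully substituted terminus and turns C6 into an exocyclic methylene, driven by the exchange of an enol ether for a ketone. The new centre C1 is a bridgehead of the resulting bicyclo[4.3.1] skeleton, so its hydrogen can only point away from the bridge.

Step 14
Reactants: 21 bridged trione; 22 (2E)-3,7-dimethylocta-2,6-dien-1-yl acetate (geranyl acetate)
Product: 23 C5-geranyl derivative of 21 (drawn as the C4 enol; E alkene retained)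
Conditions: Pd(PPh3)4 (5 mol%), Et3N (1.2 equiv), 22 (1.05 equiv), THF, 40 °C
Reagents that add atoms: none
Why: Tsuji–Trost allylation: zerovalent palladium ionises the acetate and the enolate of the C4–C5–C9 dione, the only unhindered acidic site, attacks the primary allyl terminus, which keeps the E geometry. O-allylated material re-ionises and funnels to the C-allyl product, and C1 is a hindered bridgehead next to C8.

Step 15
Reactants: 23 C5-geranyl derivative of 21
Product: 24 C5-bromo-C5-geranyl triketone (both C5 epimers)
Conditions: NBS (1.0 equiv), CH2Cl2, −78 °C
Reagents that add atoms: N-bromosuccinimide, O=C1CCC(=O)N1Br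
Why: Electrophilic bromination of the enol at C5, its only nucleophilic carbon; C1–H cannot enolise without a strained bridgehead double bond, and the isolated alkenes are far slower at −78 °C. The configuration at C5 does not matter because the next step passes through the planar radical.

Step 16
Reactants: 24 C5-bromo-C5-geranyl triketone
Product: 25 caged triketone (28 lacking the benzoyl group; C1–H; cage centres C3 C5 C7 C11 as in 28)
Conditions: Bu3SnH (1.2 equiv, syringe pump), AIBN (0.2 equiv), PhH (0.005 M), 80 °C
Reagents that add atoms: none
Why: Tin-mediated reductive radical cyclisation: the α,α-diacyl radical at C5 adds to the CH2 terminus C6 of the 1,1-disubstituted alkene in the 6-endo mode, which carbonyl-flanked radicals and 1,1-disubstituted alkenes favour over 5-exo attack at the substituted carbon C7; this closes ring A and the cage. The tertiary radical at C7 can take hydrogen from Bu3SnH only on its outer face and C5 is a bridgehead, so both new centres are fixed by the cage.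

Step 17
Reactants: 25 caged triketone; 26 benzoyl chloride
Product: 28 CNP0168637.1, via bridgehead organolithium 27 (not isolated)
Conditions: lithium 2,2,6,6-tetramethylpiperidide (1.5 equiv), THF, −78 °C; then 26, −78 to 0 °C
Reagents that add atoms: none
Why: Bridgehead deprotonation–acylation, a known reaction type for bridgehead positions of bicyclo[3.3.1]nonane-2,9-diones: C1–H is the only acidic hydrogen left, the carbanion cannot flatten into an O-nucleophilic enolate and is therefore acylated on carbon with retention. The hindered amide base should not add to the non-enolisable ketones at −78 °C.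

## Compound list

1 | methyl 3,3-dimethylpent-4-enoate | COC(=O)CC(C)(C)C=C | starting material
2 | 3,3-dimethylpent-4-en-1-ol | OCCC(C)(C)C=C | intermediate
3 | 5-iodo-3,3-dimethylpent-1-ene | ICCC(C)(C)C=C | intermediate
4 | 3,5-dimethoxyphenol | COc1cc(O)cc(OC)c1 | starting material
5 | (3,5-dimethoxyphenoxy)tri(propan-2-yl)silane | COc1cc(OC)cc(O[Si](C(C)C)(C(C)C)C(C)C)c1 | intermediate
6 | {2,6-dimethoxy-4-[tri(propan-2-yl)silyloxy]phenyl}lithium | [Li]c1c(OC)cc(O[Si](C(C)C)(C(C)C)C(C)C)cc1OC | intermediate (not isolated)
7 | [4-(3,3-dimethylpent-4-en-1-yl)-3,5-dimethoxyphenoxy]tri(propan-2-yl)silane | C=CC(C)(C)CCc1c(OC)cc(O[Si](C(C)C)(C(C)C)C(C)C)cc1OC | intermediate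
8 | methyl prop-2-en-1-yl carbonate (allyl methyl carbonate) | COC(=O)OCC=C | starting material
9 | (2E)-6-{2,6-dimethoxy-4-[tri(propan-2-yl)silyloxy]phenyl}-4,4-dimethylhex-2-en-1-yl methyl carbonate | COC(=O)OC/C=C/C(C)(C)CCc1c(OC)cc(O[Si](C(C)C)(C(C)C)C(C)C)cc1OC | intermediate
10 | (2E)-6-(4-hydroxy-2,6-dimethoxyphenyl)-4,4-dimethylhex-2-en-1-yl methyl carbonate | COC(=O)OC/C=C/C(C)(C)CCc1c(OC)cc(O)cc1OC | intermediate
11 | (1R)-1-ethenyl-6,10-dimethoxy-2,2-dimethylspiro[4.5]deca-6,9-dien-8-one | C=C[C@@H]1C(C)(C)CCC12C(OC)=CC(=O)C=C2OC | intermediate
12 | carbon monoxide | [C-]#[O+] | starting material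
13 | 3-[(1R)-6,10-dimethoxy-2,2-dimethyl-8-oxospiro[4.5]deca-6,9-dien-1-yl]propanal | O=CCC[C@@H]1C(C)(C)CCC12C(OC)=CC(=O)C=C2OC | intermediate
14 | 2,2-dimethoxypropane | COC(C)(C)OC | starting material
15 | trimethylsilyl enol ether of 13 (E/Z mixture) | C[Si](C)(C)OC=CC[C@@H]1C(C)(C)CCC12C(OC)=CC(=O)C=C2OC | intermediate (not isolated)
16 | 2-{[(1R)-6,10-dimethoxy-2,2-dimethyl-8-oxospiro[4.5]deca-6,9-dien-1-yl]methyl}-3-methoxy-3-methylbutanal (both epimers at the aldehyde α-carbon) | COC(C)(C)C(C=O)C[C@@H]1C(C)(C)CCC12C(OC)=CC(=O)C=C2OC | intermediate (not isolated)
17 | 2-{[(1R)-6,10-dimethoxy-2,2-dimethyl-8-oxospiro[4.5]deca-6,9-dien-1-yl]methyl}-3-methylbut-2-enal | CC(C)=C(C=O)C[C@@H]1C(C)(C)CCC12C(OC)=CC(=O)C=C2OC | intermediate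
18 | (1R)-1-[2-(hydroxymethyl)-3-methylbut-2-en-1-yl]-6,10-dimethoxy-2,2-dimethylspiro[4.5]deca-6,9-dien-8-one | CC(C)=C(CO)C[C@@H]1C(C)(C)CCC12C(OC)=CC(=O)C=C2OC | intermediate
19 | (1R)-1-[2-(hydroxymethyl)-3-methylbut-2-en-1-yl]-2,2-dimethylspiro[4.5]decane-6,8,10-trione (triketone tautomer drawn) | CC(C)=C(CO)C[C@@H]1C(C)(C)CCC12C(=O)CC(=O)CC2=O | intermediate
20 | tethered allyl enol ether: O2 bonded to C6 in a seven-membered ring, C1=C2 enol ether, ketones at C9 and C4, C5H2, exocyclic C7=C8Me2, C2 arm cis to C10 on the cyclopentane, C11 R | CC(C)=C1COC2=CC(=O)CC(=O)[C@@]23CCC(C)(C)[C@H]3C1 | intermediate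
21 | bridged trione: C1–C8 bond, exocyclic C7=C6H2, ketones at C2, C4 and C9, C5H2, C1–H anti to the C10 bridge (triketone tautomer drawn) | C=C1C[C@@H]2C(C)(C)CC[C@]2(C(=O)CC3=O)C(=O)[C@@H]3C1(C)C | intermediate
22 | (2E)-3,7-dimethylocta-2,6-dien-1-yl acetate (geranyl acetate) | CC(=O)OC/C=C(\C)CCC=C(C)C | starting material
23 | C5-[(2E)-3,7-dimethylocta-2,6-dien-1-yl] derivative of 21 (C4 enol drawn) | C=C1C[C@@H]2C(C)(C)CC[C@]2(C(O)=C(C/C=C(\C)CCC=C(C)C)C3=O)C(=O)[C@@H]3C1(C)C | intermediate
24 | C5-bromo-C5-geranyl triketone (both C5 epimers; other centres as in 21) | C=C1C[C@@H]2C(C)(C)CC[C@]2(C(=O)C(Br)(C/C=C(\C)CCC=C(C)C)C3=O)C(=O)[C@@H]3C1(C)C | intermediate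
25 | caged triketone: 28 with hydrogen in place of the benzoyl group at C1 | CC(C)=CCC/C(C)=C/C[C@@]12C[C@H]3C[C@@H]4C(C)(C)CC[C@]4(C1=O)C(=O)[C@@H](C2=O)C3(C)C | intermediate
26 | benzoyl chloride | O=C(Cl)c1ccccc1 | starting material
27 | C1-lithio derivative of 25 | CC(C)=CCC/C(C)=C/C[C@@]12C[C@H]3C[C@@H]4C(C)(C)CC[C@]4(C1=O)C(=O)[C@@]([Li])(C2=O)C3(C)C | intermediate (not isolated)
28 | CNP0168637.1: (1S,3S,5R,7R,11R) caged trione with benzoyl on C1, (E)-geranyl on C5, gem-dimethyl at C8 and C12 (numbering of this text) | CC(C)=CCC/C(C)=C/C[C@@]12C[C@H]3C[C@@H]4C(C)(C)CC[C@]4(C1=O)C(=O)[C@@](C(=O)c1ccccc1)(C2=O)C3(C)C | target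

## Step count and least certain steps

Total step count: 17. Longest linear sequence: 16 steps (1 to 28 through steps 1, 2 and 4–17); the one-step branch 4 to 5 (step 3) joins at step 4.

Step 7 (key step). Most likely to go wrong: the allyl complex may form slowly from an internal alkene next to a quaternary carbon, and C–C bond formation between that hindered terminus and an ipso carbon flanked by two methoxy groups may be slow. β-Hydride loss to a diene, intermolecular O-allylation or an unselective background pathway could then take over. The fallback keeps the same bond and ring but generates the allyl complex differently; it sets out from 7 and comes back at 11. Oxidative cleavage of the vinyl group (OsO4 cat., NaIO4, 2,6-lutidine) gives aldehyde F1, and vinylmagnesium bromide gives the racemic branched allylic alcohol F2. Bu4NF frees phenol F3, which is cyclised with [Ir(cod)Cl]2, a binaphthol-derived phosphoramidite–alkene ligand and Zn(OTf)2 as promoter. Under such conditions racemic branched allylic alcohols are ionised directly and converge on one enantiomer, and the complex forms from a terminal alkene and a secondary carbinol instead of a hindered internal alkene.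

Step 12. Most likely to go wrong: alkylation at carbon (C1 attacking C6) instead of at O2, or intermolecular etherification. The fallback sets out from 19 and comes back at 20 without any new compound. Acid-catalysed dehydrative enol etherification (pyridinium p-toluenesulfonate, PhH, reflux, molecular sieves) joins the alcohol oxygen to C2 by addition–elimination at the carbonyl carbon instead of SN2 at C6, a pathway that cannot alkylate carbon.

Step 13. Most likely to go wrong: at the temperature the bridged boat transition state needs, the acidic enol of 20 may catalyse ionisation of the allyl–oxygen bond, leading to recombination at C6 or elimination instead of the concerted shift. The fallback removes the acidic hydrogen; it sets out from 18 and comes back at 21. Catalytic t-BuOK in PhMe with removal of methanol lets the tethered alkoxide exchange with the C2 methoxy group by addition–elimination (only the C2 arm is in reach), giving methyl enol ether F4. The [3,3] shift is run on F4 to give F5, and aqueous HCl then hydrolyses the remaining enol ether to 21, which has no acid-sensitive allylic alcohol.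

Step 16. Most likely to go wrong: reduction of the C5 radical by the tin hydride before ring closure, or 5-exo closure onto C7. The fallback forms C5–C6 by carbenoid chemistry; it sets out from 21 and comes back at 25. Diazo transfer (4-acetamidobenzenesulfonyl azide, Et3N) gives diazo dione F6, Rh2(esp)2 gives cyclopropane F7 by addition across C7=C6, and SmI2 cleaves the C5–C7 bond (the one that leaves a tertiary radical) to give the caged triketone F8. Bridgehead deprotonation at the less hindered C5 (LiN(iPr)2, THF, −78 °C) and geranyl bromide then give 25.

Step 17. Most likely to go wrong: capture of the hindered bridgehead carbanion by the acid chloride may be slower than proton return, or the acid chloride may be consumed by the amide base. The fallback uses a smaller electrophile and a separate oxidation; it sets out from 25 and comes back at 28. The bridgehead anion (lithium 2,2,6,6-tetramethylpiperidide, THF, −78 °C) is added to benzaldehyde to give carbinol F9, which Dess–Martin periodinane oxidises to 28.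

## Further compounds

F1 | step 7 | 4-{2,6-dimethoxy-4-[tri(propan-2-yl)silyloxy]phenyl}-2,2-dimethylbutanal | O=CC(C)(C)CCc1c(OC)cc(O[Si](C(C)C)(C(C)C)C(C)C)cc1OC
F2 | step 7 | rac-6-{2,6-dimethoxy-4-[tri(propan-2-yl)silyloxy]phenyl}-4,4-dimethylhex-1-en-3-ol | C=CC(O)C(C)(C)CCc1c(OC)cc(O[Si](C(C)C)(C(C)C)C(C)C)cc1OC
F3 | step 7 | rac-4-(4-hydroxy-3,3-dimethylhex-5-en-1-yl)-3,5-dimethoxyphenol | C=CC(O)C(C)(C)CCc1c(OC)cc(O)cc1OC
F0 | step 12 | none | none
F4 | step 13 | C4 methyl enol ether analogue of 20 (C4-methoxy dienone; stereocentres as in 20) | CC(C)=C1COC2=CC(=O)C=C(OC)[C@@]23CCC(C)(C)[C@H]3C1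
F5 | step 13 | C4 methyl enol ether of 21 (stereocentres as in 21) | C=C1C[C@@H]2C(C)(C)CC[C@]2(C(OC)=CC3=O)C(=O)[C@@H]3C1(C)C
F6 | step 16 | C5-diazo derivative of 21 | C=C1C[C@@H]2C(C)(C)CC[C@]2(C(=O)C3=[N+]=[N-])C(=O)[C@@H](C3=O)C1(C)C
F7 | step 16 | cyclopropane-bridged triketone (C5, C6, C7 three-membered ring; C1–H) | [C@]125C[C@@]53C[C@@H]4C(C)(C)CC[C@]4(C1=O)C(=O)[C@@H](C2=O)C3(C)C
F8 | step 16 | caged triketone with hydrogen at both C5 and C1 | [C@@H]12C[C@H]3C[C@@H]4C(C)(C)CC[C@]4(C1=O)C(=O)[C@@H](C2=O)C3(C)C
F9 | step 17 | C1-[hydroxy(phenyl)methyl] caged triketone (both carbinol epimers) | CC(C)=CCC/C(C)=C/C[C@@]12C[C@H]3C[C@@H]4C(C)(C)CC[C@]4(C1=O)C(=O)[C@@](C(O)c1ccccc1)(C2=O)C3(C)C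
A1 | alternative 1 | caged C4 aldol with C2 silyl ether and C9 ketone | CC(C)=CCC/C(C)=C/C[C@@]12C[C@H]3C[C@@H]4C(C)(C)CC[C@]4([C@@H]1O)[C@@H](O[Si](C)(C)C(C)(C)C)[C@@H](C2=O)C3(C)C
A2 | alternative 1 | keto aldehyde precursor (C4 aldehyde on C3; C5–H, either epimer) | CC(C)=CCC/C(C)=C/CC2C[C@H]3C[C@@H]4C(C)(C)CC[C@]4(C=O)[C@@H](O[Si](C)(C)C(C)(C)C)[C@@H](C2=O)C3(C)C
A3 | alternative 2 | cyclopropane-bridged benzoyl trione (C5, C6, C7 three-membered ring) | [C@]125C[C@@]53C[C@@H]4C(C)(C)CC[C@]4(C1=O)C(=O)[C@@](C(=O)c6ccccc6)(C2=O)C3(C)C
A4 | alternative 2 | C5-diazo C1-benzoyl trione with exocyclic C7=C6 alkene | C=C1C[C@@H]2C(C)(C)CC[C@]2(C(=O)C3=[N+]=[N-])C(=O)[C@@](C(=O)c4ccccc4)(C3=O)C1(C)C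
A5 | alternative 3 | dimethyl 2-(benzyloxymethyl)-3,3-dimethylcyclopentane-1,1-dicarboxylate | COC(=O)C1(C(=O)OC)CCC(C)(C)[C@H]1COCc2ccccc2
A6 | alternative 3 | dimethyl 2-[2-(benzyloxy)ethylidene]propanedioate | COC(=O)C(=CCOCc1ccccc1)C(=O)OC
A7 | alternative 3 | 1,3-dioxoisoindolin-2-yl 4-chloro-2,2-dimethylbutanoate | CC(C)(CCCl)C(=O)ON1C(=O)c2ccccc2C1=O
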